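In the 2.5 min given to this flask, closed and isothermal, G turns J into E while Q dissolves from gas held at constant pressure.

| flask | J | Q | G | remark | time |
|---|---|---|---|---|---|
| winter | 0.20 M | 44 mM (held) | 1.5 mM | run made earlier |  |
| dawn | 0.80 M | 44 mM (held) | 1.5 mM | run made earlier |  |
| noon | 0.40 M | 44 mM (held) | 3 mM | run made earlier |  |
| flask | 0.40 M | 44 mM (held) | 1.5 mM |  | 2.5 min |

| run | time / s | E / % |
|---|---|---|
| winter | 10.0 | 17.8 |
| winter | 20.0 | 34.1 |
| winter | 50.0 | 68.9 |
| winter | 120 | 91.9 |
| dawn | 30.0 | 21.0 |
| dawn | 60.0 | 38.1 |
| dawn | 90.0 | 47.0 |
| dawn | 120 | 54.9 |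
| noon | 10.0 | 13.0 |
| noon | 20.0 | 24.3 |
| noon | 50.0 | 59.1 |
| noon | 120 | 85.9 |

(scatter of a reading: 1 percentage point)

- at the start none of Q is in solution

- how much E there is at 2.5 min, in percent of the J charged
- the change that raises the amount of E at 2.5 min, in percent of the J charged most ("none" if none brings more than 2 percentage points) (delta / alpha / zeta / none)
- amount of E at 2.5 min, in percent of the J charged, after zeta

- delta: doubling the amount of G, all else as stated
- alpha: doubling the transfer coefficient of Q, all else as stated
- zeta: doubling the saturation concentration of Q, all else as stated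

Two readings seem not to go together. The winter run makes E at 3.56 mM s⁻¹ up to its first reading, from a charge of 0.20 M of J. The dawn run, with the same G, makes E at 2.11 mM s⁻¹ between its last two readings, slower, although it still holds 0.361 M of J, more than the winter charge. The dawn stretch also comes later in its run than the winter stretch and holds more E, 0.439 M at its last reading against 0.0356 M at the winter's first, so the reckoning here supposes that E wears G down as it accumulates, as in catalyst poisoning. The quantity to watch is then mean cE multiplied by time. Replacing the flask's curve by a mean of half its J charge gives 30.0 M·s, the E-exposure. The area under the dawn readings is 32.1 M·s, about the same, so this reckoning expects the flask to end in a slow stretch, though it yields no percentage.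

The forecast gives 86%, names zeta as best and gives 98.5% after it, holding that “The slowdown therefore follows time, not E or J”, which is a different reading from the one here.

The flask gives 78.5%; zeta is best, gaining 15 percentage points, and reaches 93.2%.

    Q ⇌ D, rate k1*(csat - [D]) (kL = 0.147 s⁻¹)
    J + D + G → G + E (k = 2480 L² mol⁻² s⁻¹)
    D → Z (k = 0.361 s⁻¹)
    G + E → L (k = 0.0887 L mol⁻¹ s⁻¹)

With G falling as the exponential of minus 0.0887 L mol⁻¹ s⁻¹ times the exposure, 30.0 M·s leaves 6.99% of the G charged, and the flask holds 5.17% of its G at 2.50 min, which corresponds to a mean cE of 0.223 M. The neighbour with 0.0060 M of G has the same J charge and so the same estimate, 6.99%, but it reaches 94.7% of E and holds 2.32% of its G, corresponding to a mean cE of 0.283 M.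

The earlier runs and the new flask stem from a simulated flask for substances that don't exist; noise was put on by code.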